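**Retrosynthetic overview**

1. The target is (2S,4R)-4',7-dihydroxyflavan bonded through C4 to C8' of (−)-epigallocatechin. The strategy rests on ring C of the upper unit (O1, C2, C3, C4, fused to ring A at C4a–C8a): ring A is a resorcinol, and C2–C3–C4 is a three-carbon chain at the aldehyde oxidation level whose C4 carries ring D.
2. Last disconnection: C2–ring B, made by adding an arylzinc nucleophile to the C2 oxocarbenium ion, trans to the C4 aryl group.
3. Key disconnection: C4–C4a and O1–C2 together, back to resorcinol and the (E)-enal on C8' of hexa-O-benzylepigallocatechin; iminium catalysis sets C4.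
4. The enal comes from (−)-epigallocatechin (rings D, F, E and C2', C3' from the chiral pool) by benzylation, C8' bromination and a one-pot lithiation/three-carbon formylation.
5. Ring order: D/F/E (given), A (resorcinol), C (key step), B (last); hydrogenolysis then frees the hydroxyl groups.

Key step: step 5

Remark: locants of the epigallocatechin (lower) unit are primed (C2', C3', C5', C7', C8'); its benzo ring is ring D, its pyran ring is ring F and its pyrogallol ring is ring E.

**Route**

Step 1
Reactants: 1 (−)-epigallocatechin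
Product: 2 penta-O-benzylepigallocatechin (benzyl ethers on O5', O7' and the three ring E oxygens; C3' hydroxyl free)
Conditions: BnBr (5.5 equiv), K2CO3, DMF, −10 °C → rt, argon
Reagents that add atoms: benzyl bromide, BrCc1ccccc1
Why: Williamson etherification under carbonate conditions should alkylate only the five phenols and leave the secondary C3' alcohol, while low temperature and exclusion of air limit C-benzylation, oxidation of the pyrogallol and epimerisation at C2'; no stereocentre is formed.

Step 2
Reactants: 2 penta-O-benzylepigallocatechin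
Product: 3 hexa-O-benzylepigallocatechin
Conditions: NaH, BnBr, Bu4NI (cat.), DMF, 0 °C → rt
Reagents that add atoms: benzyl bromide, BrCc1ccccc1
Why: Williamson etherification of the C3' alkoxide should proceed without touching C2', because with all phenols capped no phenoxide-driven opening of ring F is possible, so the 2',3'-cis configuration is kept and the whole lower unit carries one type of protecting group.

Step 3
Reactants: 3 hexa-O-benzylepigallocatechin
Product: 4 8'-bromo-hexa-O-benzylepigallocatechin
Conditions: NBS (1.0 equiv), CH2Cl2, −40 → 0 °C, dark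
Reagents that add atoms: N-bromosuccinimide, O=C1CCC(=O)N1Br
Why: Electrophilic aromatic bromination should take place on ring D, the phloroglucinol-type and most nucleophilic arene, and at C8' in preference to C6', which is flanked by two benzyloxy groups, as is usual for 5,7-di-O-benzyl flavan-3-ols.

Step 4
Reactants: 4 8'-bromo-hexa-O-benzylepigallocatechin
Product: 7 (E)-3-(hexa-O-benzylepigallocatechin-8'-yl)prop-2-enal, via aryllithium 5 (not isolated), via lithium alkoxide adduct 6 (not isolated)
Conditions: n-BuLi, THF, −78 °C; Me2NCH=CHCHO, −78 → 0 °C; 1 M HCl (aq.), 0 °C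
Reagents that add atoms: (E)-3-(dimethylamino)acrolein, CN(C)/C=C/C=O; water, O
Why: Bromine–lithium exchange gives 5, which adds to the carbonyl group of the vinylogous formamide to give 6, and aqueous acid then expels the hydroxyl group through the enamine and hydrolyses the vinylogous iminium ion to the thermodynamically preferred (E)-enal (vinylogous Bouveault-type formylation), with no stereocentre formed or touched.

Step 5
Reactants: 7 (E)-3-(hexa-O-benzylepigallocatechin-8'-yl)prop-2-enal; 8 resorcinol
Product: 10 (4R)-4-(hexa-O-benzylepigallocatechin-8'-yl)chromane-2,7-diol (both C2 anomers), via 3,3-diarylpropanal 9 (not isolated)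
Conditions: 8 (3 equiv), (S)-2-[diphenyl(trimethylsilyloxy)methyl]pyrrolidine (20 mol %), PhCO2H (20 mol %), CH2Cl2–MeCN, 0 °C → rt
Reagents that add atoms: none
Why: Condensation of 7 with the (S)-configured amine gives the (E)-iminium ion, whose Re face at C-β is covered by the diphenyl(trimethylsilyloxy)methyl group, so resorcinol, activated through a hydroxyl group by the benzoate counter-ion, should add through its C4 to the open Si face and set C4 of the flavan as R under catalyst control, the influence of the remote C2'/C3' centres being expected to be small. The enamine so formed is protonated and hydrolysed to aldehyde 9, and the hydroxyl group ortho to the new bond adds to the carbonyl group in a 6-exo-trig closure that forms O1–C2 and ring C as lactol 10, whose anomeric mixture is of no consequence. The closest known reaction is the diarylprolinol silyl ether-catalysed Friedel–Crafts alkylation/hemiacetalisation of naphthols and alkoxyphenols with β-aryl enals to 4-aryl-chroman-2-ols. The step needs site selectivity on the arene, conjugate rather than direct addition, and mono-alkylation: C4 and C6 of resorcinol are equivalent, each ortho to one hydroxyl and para to the other, so both give the 7-hydroxy pattern and a ring that can close, the flanked C2 is shut off by the di-ortho-substituted β-aryl group, the bulky amine disfavours attack at the iminium carbon, and excess resorcinol suppresses a second alkylation. The electron-rich, hindered ring D lowers the electrophilicity of the iminium ion, which is why the free diol is used as the ring A partner in place of a less nucleophilic mono-ether with a non-cyclisable competing position, and why high concentration and long reaction time are planned.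

Step 6
Reactants: 10 (4R)-4-(hexa-O-benzylepigallocatechin-8'-yl)chromane-2,7-diol
Product: 11 (4R)-2,7-diacetoxy-4-(hexa-O-benzylepigallocatechin-8'-yl)chromane (both C2 anomers)
Conditions: Ac2O, pyridine, DMAP (cat.), CH2Cl2, 0 °C → rt
Reagents that add atoms: acetic anhydride, CC(=O)OC(C)=O
Why: DMAP-catalysed O-acylation should turn the lactol hydroxyl into an anomeric acetate leaving group and mask the C7 phenol as an ester that also lowers the electron density of ring A before the Lewis acid step; C4 is untouched.

Step 7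
Reactants: 12 1-benzyloxy-4-bromobenzene
Product: 14 4-benzyloxyphenylzinc bromide, via 4-benzyloxyphenylmagnesium bromide 13 (not isolated)
Conditions: Mg, THF, rt → 40 °C; ZnBr2 (1.0 equiv), 0 °C → rt; THF largely exchanged for toluene
Reagents that add atoms: zinc bromide, Br[Zn]Br
Why: Grignard formation followed by transmetalation with one equivalent of ZnBr2 should give the arylzinc bromide, one aryl group per zinc, which is nucleophilic towards oxocarbenium ions but inert towards the aryl acetate of 11; removing most of the THF keeps the donor solvent from tying up BF3·OEt2 in the next step.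

Step 8
Reactants: 11 (4R)-2,7-diacetoxy-4-(hexa-O-benzylepigallocatechin-8'-yl)chromane; 14 4-benzyloxyphenylzinc bromide
Product: 15 (2S,4R)-7-acetoxy-2-(4-benzyloxyphenyl)-4-(hexa-O-benzylepigallocatechin-8'-yl)chromane
Conditions: 14 (2 equiv), BF3·OEt2, CH2Cl2–toluene, −78 → −20 °C; 1 M HCl (aq.), 0 °C
Reagents that add atoms: none
Why: BF3·OEt2 ionises the anomeric acetate to the C2 oxocarbenium ion, and the arylzinc bromide transfers its aryl group as in Lewis acid-mediated C-arylation of lactol acetates and glycosyl donors with arylzinc reagents; the C4 aryl group, held pseudoaxial by peri strain with C5–H, blocks the syn face through a 1,3-diaxial clash, so ring B should enter anti and give the 2,4-trans (2S) isomer under substrate control.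

Step 9
Reactants: 15 (2S,4R)-7-acetoxy-2-(4-benzyloxyphenyl)-4-(hexa-O-benzylepigallocatechin-8'-yl)chromane
Product: 16 (2S,4R)-2-(4-benzyloxyphenyl)-4-(hexa-O-benzylepigallocatechin-8'-yl)chroman-7-ol
Conditions: K2CO3, MeOH–THF, rt
Reagents that add atoms: none
Why: Base-catalysed transesterification removes the aryl acetate while every other oxygen is still a benzyl ether, so the only base-labile group is cleaved before the air-sensitive polyphenol is set free; no stereocentre is affected.

Step 10
Reactants: 16 (2S,4R)-2-(4-benzyloxyphenyl)-4-(hexa-O-benzylepigallocatechin-8'-yl)chroman-7-ol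
Product: 17 (2S,4R)-2-(4-hydroxyphenyl)-4-[(2R,3R)-3,5,7-trihydroxy-2-(3,4,5-trihydroxyphenyl)chroman-8-yl]chroman-7-ol (target)
Conditions: H2 (1 atm), Pd(OH)2/C, THF–MeOH, rt
Reagents that add atoms: none
Why: Catalytic hydrogenolysis should cleave the six aryl benzyl ethers and the secondary C3' benzyl ether, while under neutral conditions at atmospheric pressure the cyclic benzylic C2–O1 and C2'–O1' ethers and the C4–C8' bond are expected to persist, leaving the four stereocentres unchanged.

**Compound list**

1 | (−)-epigallocatechin (2'R,3'R) | c1c(O)cc(O)c2c1O[C@H](c1cc(O)c(O)c(O)c1)[C@H](O)C2 | starting material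
2 | penta-O-benzylepigallocatechin (C3' hydroxyl free) | c1c(OCc3ccccc3)cc(OCc3ccccc3)c2c1O[C@H](c1cc(OCc3ccccc3)c(OCc3ccccc3)c(OCc3ccccc3)c1)[C@H](O)C2 | intermediate
3 | hexa-O-benzylepigallocatechin | c1c(OCc3ccccc3)cc(OCc3ccccc3)c2c1O[C@H](c1cc(OCc3ccccc3)c(OCc3ccccc3)c(OCc3ccccc3)c1)[C@H](OCc1ccccc1)C2 | intermediate
4 | 8'-bromo-hexa-O-benzylepigallocatechin | Brc1c(OCc3ccccc3)cc(OCc3ccccc3)c2c1O[C@H](c1cc(OCc3ccccc3)c(OCc3ccccc3)c(OCc3ccccc3)c1)[C@H](OCc1ccccc1)C2 | intermediate
5 | 8'-lithio-hexa-O-benzylepigallocatechin (not isolated) | [Li]c1c(OCc3ccccc3)cc(OCc3ccccc3)c2c1O[C@H](c1cc(OCc3ccccc3)c(OCc3ccccc3)c(OCc3ccccc3)c1)[C@H](OCc1ccccc1)C2 | intermediate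
6 | lithium (E)-3-(dimethylamino)-1-(hexa-O-benzylepigallocatechin-8'-yl)prop-2-en-1-olate (carbinol carbon unassigned, not isolated) | [Li]OC(/C=C/N(C)C)c1c(OCc3ccccc3)cc(OCc3ccccc3)c2c1O[C@H](c1cc(OCc3ccccc3)c(OCc3ccccc3)c(OCc3ccccc3)c1)[C@H](OCc1ccccc1)C2 | intermediate
7 | (E)-3-(hexa-O-benzylepigallocatechin-8'-yl)prop-2-enal | O=C/C=C/c1c(OCc3ccccc3)cc(OCc3ccccc3)c2c1O[C@H](c1cc(OCc3ccccc3)c(OCc3ccccc3)c(OCc3ccccc3)c1)[C@H](OCc1ccccc1)C2 | intermediate
8 | resorcinol | Oc1cccc(O)c1 | starting material
9 | (3R)-3-(2,4-dihydroxyphenyl)-3-(hexa-O-benzylepigallocatechin-8'-yl)propanal (not isolated) | O=CC[C@@H](c1c(OCc3ccccc3)cc(OCc3ccccc3)c2c1O[C@H](c1cc(OCc3ccccc3)c(OCc3ccccc3)c(OCc3ccccc3)c1)[C@H](OCc1ccccc1)C2)c1ccc(O)cc1O | intermediate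
10 | (4R)-4-(hexa-O-benzylepigallocatechin-8'-yl)chromane-2,7-diol (both C2 anomers) | OC1C[C@@H](c2c(OCc5ccccc5)cc(OCc5ccccc5)c3c2O[C@H](c4cc(OCc5ccccc5)c(OCc5ccccc5)c(OCc5ccccc5)c4)[C@H](OCc5ccccc5)C3)c2ccc(O)cc2O1 | intermediate
11 | (4R)-2,7-diacetoxy-4-(hexa-O-benzylepigallocatechin-8'-yl)chromane (both C2 anomers) | CC(=O)OC1C[C@@H](c2c(OCc5ccccc5)cc(OCc5ccccc5)c3c2O[C@H](c4cc(OCc5ccccc5)c(OCc5ccccc5)c(OCc5ccccc5)c4)[C@H](OCc5ccccc5)C3)c2ccc(OC(C)=O)cc2O1 | intermediate
12 | 1-benzyloxy-4-bromobenzene | Brc1ccc(OCc2ccccc2)cc1 | starting material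
13 | 4-benzyloxyphenylmagnesium bromide (not isolated) | Br[Mg]c1ccc(OCc2ccccc2)cc1 | intermediate
14 | 4-benzyloxyphenylzinc bromide | Br[Zn]c1ccc(OCc2ccccc2)cc1 | intermediate
15 | (2S,4R)-7-acetoxy-2-(4-benzyloxyphenyl)-4-(hexa-O-benzylepigallocatechin-8'-yl)chromane | C(Oc1ccc([C@@H]2C[C@@H](c3c(OCc6ccccc6)cc(OCc6ccccc6)c4c3O[C@H](c5cc(OCc6ccccc6)c(OCc6ccccc6)c(OCc6ccccc6)c5)[C@H](OCc6ccccc6)C4)c3ccc(OC(C)=O)cc3O2)cc1)c1ccccc1 | intermediate
16 | (2S,4R)-2-(4-benzyloxyphenyl)-4-(hexa-O-benzylepigallocatechin-8'-yl)chroman-7-ol | C(Oc1ccc([C@@H]2C[C@@H](c3c(OCc6ccccc6)cc(OCc6ccccc6)c4c3O[C@H](c5cc(OCc6ccccc6)c(OCc6ccccc6)c(OCc6ccccc6)c5)[C@H](OCc6ccccc6)C4)c3ccc(O)cc3O2)cc1)c1ccccc1 | intermediate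
17 | (2S,4R)-2-(4-hydroxyphenyl)-4-[(2R,3R)-3,5,7-trihydroxy-2-(3,4,5-trihydroxyphenyl)chroman-8-yl]chroman-7-ol | Oc1ccc([C@@H]2C[C@@H](c3c(O)cc(O)c4c3O[C@H](c3cc(O)c(O)c(O)c3)[C@H](O)C4)c3ccc(O)cc3O2)cc1 | target

**Step count**

Total: 10 steps. Longest linear sequence: 9 steps (steps 1–6, 8, 9, 10 from (−)-epigallocatechin); step 7 is a one-step branch.

**Steps most likely to fail**

Step 5. The conjugate addition may be slow, because the iminium ion carries a strongly donating, di-ortho-substituted β-aryl group. That would leave room for direct addition at the iminium carbon, a second alkylation of ring A, or weak enantioface control if the lower unit is mismatched with the catalyst. The fallback sets out from 4 and returns at 10. Bromine–lithium exchange of 4 (n-BuLi, THF, −78 °C) and quenching with DMF should give hexa-O-benzylepigallocatechin-8'-carbaldehyde F1. Knoevenagel condensation with Meldrum's acid (pyrrolidinium acetate, benzene, rt) should give the arylidene Meldrum's acid F2, a far stronger acceptor than the iminium ion. Yb(OTf)3-catalysed Friedel–Crafts alkylation/lactonisation of F2 with resorcinol 8 (MeNO2, 60 °C, with loss of acetone and carbon dioxide) should give the 7-hydroxy-4-aryl-3,4-dihydrocoumarin as two C4 epimers. These are diastereomers because of the lower unit, so chromatography should deliver the (4R)-7-hydroxy-4-(hexa-O-benzylepigallocatechin-8'-yl)chroman-2-one F3. Reduction with i-Bu2AlH (CH2Cl2, −78 °C) then leads to lactol 10.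

Step 8. Facial selectivity at C2 may be insufficient. The oxocarbenium ion may also lose the C3 proton to give a 4H-chromene, the aryl group may pass from zinc to boron, or the cation may be captured by C6' of a second molecule. The fallback sets out from 10 and returns at 16. An excess of Grignard reagent 13, prepared as in step 7 (THF, 0 °C → rt), should add to the open-chain aldehyde tautomer of 10 and give the 1,3-diarylpropan-1-ol as two carbinol epimers, which are separated by chromatography. The (1R,3R)-1-(4-benzyloxyphenyl)-3-(2,4-dihydroxyphenyl)-3-(hexa-O-benzylepigallocatechin-8'-yl)propan-1-ol F4 is then cyclised under Mitsunobu conditions (PPh3, diisopropyl azodicarboxylate, THF, 0 °C, high dilution). The hydroxyl group ortho to the chain displaces the activated benzylic oxygen with inversion, closing O1–C2 to the (2S)-flavan 16. Here C2 is fixed by the separated carbinol, not by the facial bias of a cation.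

Step 4. The aryllithium may deprotonate a neighbouring benzylic ether (with Wittig rearrangement) or be protonated to the debrominated arene, and the acid-induced elimination to the enal may be incomplete. The fallback sets out from 4 and returns at 7. Suzuki–Miyaura coupling of 4 with (E)-2-(3,3-diethoxyprop-1-enyl)-4,4,5,5-tetramethyl-1,3,2-dioxaborolane (Pd(OAc)2, 2-dicyclohexylphosphino-2',6'-dimethoxybiphenyl, K3PO4, toluene–water, 80 °C) should give (E)-3-(hexa-O-benzylepigallocatechin-8'-yl)prop-2-enal diethyl acetal F5. Mild hydrolysis (pyridinium 4-toluenesulfonate, acetone–water, rt) then releases enal 7 without any organolithium intermediate.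

**Further compounds**

F1 | step 5 | hexa-O-benzylepigallocatechin-8'-carbaldehyde | O=Cc1c(OCc3ccccc3)cc(OCc3ccccc3)c2c1O[C@H](c1cc(OCc3ccccc3)c(OCc3ccccc3)c(OCc3ccccc3)c1)[C@H](OCc1ccccc1)C2
F2 | step 5 | 5-[(hexa-O-benzylepigallocatechin-8'-yl)methylidene]-2,2-dimethyl-1,3-dioxane-4,6-dione | CC1(C)OC(=O)C(=Cc2c(OCc5ccccc5)cc(OCc5ccccc5)c3c2O[C@H](c4cc(OCc5ccccc5)c(OCc5ccccc5)c(OCc5ccccc5)c4)[C@H](OCc5ccccc5)C3)C(=O)O1
F3 | step 5 | (4R)-7-hydroxy-4-(hexa-O-benzylepigallocatechin-8'-yl)chroman-2-one | O=C1C[C@@H](c2c(OCc5ccccc5)cc(OCc5ccccc5)c3c2O[C@H](c4cc(OCc5ccccc5)c(OCc5ccccc5)c(OCc5ccccc5)c4)[C@H](OCc5ccccc5)C3)c2ccc(O)cc2O1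
F4 | step 8 | (1R,3R)-1-(4-benzyloxyphenyl)-3-(2,4-dihydroxyphenyl)-3-(hexa-O-benzylepigallocatechin-8'-yl)propan-1-ol | C(Oc1ccc([C@H](O)C[C@@H](c3c(OCc6ccccc6)cc(OCc6ccccc6)c4c3O[C@H](c5cc(OCc6ccccc6)c(OCc6ccccc6)c(OCc6ccccc6)c5)[C@H](OCc6ccccc6)C4)c3ccc(O)cc3O)cc1)c1ccccc1
F5 | step 4 | (E)-3-(hexa-O-benzylepigallocatechin-8'-yl)prop-2-enal diethyl acetal | CCOC(OCC)/C=C/c1c(OCc3ccccc3)cc(OCc3ccccc3)c2c1O[C@H](c1cc(OCc3ccccc3)c(OCc3ccccc3)c(OCc3ccccc3)c1)[C@H](OCc1ccccc1)C2
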